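All runs are simulated for an exercise, noise included.

In the epsilon run, product came at 9.39 × 10⁻⁴ M h⁻¹ over the first 9.8 h, but at 2.12 × 10⁻⁴ M h⁻¹ from 22 h to 47 h, a fall by a factor of 4.43. Here is what you have to work with, and what is asked.

common to all: free catalyst 4.00 × 10⁻⁴ M
- epsilon: starting material 0.0800 M; coupling partner 0.200 M
- gamma: starting material 0.0320 M; coupling partner 0.152 M
- delta: starting material 0.0800 M; coupling partner 0.300 M
- zeta: starting material 0.0320 M; coupling partner 0.0800 M; time 47 h

| epsilon run: time / h | epsilon run: [product] / M | gamma run: time / h | gamma run: [product] / M | delta run: time / h | delta run: [product] / M |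
|---|---|---|---|---|---|
| 1.7 | 0.0018 | 1.7 | 0.0012 | 1.7 | 0.0012 |
| 5.1 | 0.0054 | 5.1 | 0.0045 | 5.1 | 0.0045 |
| 9.8 | 0.0092 | 9.8 | 0.0048 | 9.8 | 0.0078 |
| 16 | 0.0126 | 16 | 0.0072 | 16 | 0.0103 |
| 22 | 0.0157 | 22 | 0.0089 | 22 | 0.0123 |
| 30 | 0.0191 | 30 | 0.0106 | 30 | 0.0135 |
| 38 | 0.0212 | 38 | 0.0106 | 38 | 0.0153 |
| 47 | 0.0210 | 47 | 0.0122 | 47 | 0.0159 |

(each reading ± 6 × 10⁻⁴ M)

- Overall: starting material + coupling partner -> product, with free catalyst as catalyst.
- Constant volume, constant temperature.
- A reading of a species includes what of it is bound.
- An order is taken over about fifteen percent of the charge, up and down.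

1. how the opening rate goes with [starting material] round the charge of the epsilon run: the exponent of the rate at two percent of starting material gone to product (one fixed amount of product, the same in the runs compared)
2. how the opening rate goes with [coupling partner] round the charge of the epsilon run: the exponent of the rate at two percent of starting material gone to product
3. product in the zeta run at 47 h, as a share of the starting material charged

By 47 h the epsilon run has turned 26.2% of its starting material, so a rate proportional to it loses a factor of 1.36, less than the 4.43 read from the readings.

So I treat the rate as fading steadily. The fade time τ is the time in which the rate drops by the factor e. The midpoints of the two stretches lie 29.6 h apart, so τ is that gap divided by the natural log of the ratio. The opening rate r is the first stretch's mean rate, carried back to time zero.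

| run | partner charged | τ | r |
|---|---|---|---|
| epsilon | 0.200 M | 19.9 h | 0.00120 M h⁻¹ |
| gamma | 0.152 M | 22.6 h | 6.09 × 10⁻⁴ M h⁻¹ |
| delta | 0.300 M | 17.3 h | 0.00106 M h⁻¹ |

Integrated, a fading rate gives product P at time t as P = rτ − rτ·e^(−t/τ): the ceiling rτ, less what the rate would still add after t.

For zeta, my own reckoning takes r from gamma, which has the same starting material charge. The delta run's r is 0.883 of the epsilon run's, so less partner should open somewhat faster, a push upward that I leave out. A straight line in the inverse of τ through epsilon and gamma, whose partner charges lie closer to zeta's than delta's does, gives zeta a τ of 28.3 h. Epsilon and gamma differ in starting material as well, so this line is a guess that lays their whole difference in τ on the partner. The ceiling is then 0.0172 M, and by 47 h the rate is down to 19.0% of its opening value. That makes 43.6% of the charge.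

The forecast gives 0.95 and −0.65 for the two orders and 40% for zeta, lower than my figure. Its ground: “all runs slow much faster than substrate loss explains, so product inhibits strongly”.

The zeta run gives 45.6%, and the orders round the charge of the epsilon run come to 0.38 in starting material and −0.13 in coupling partner.

    free catalyst + starting material → catalyst-substrate complex (180.7 M⁻¹ h⁻¹)
    catalyst-substrate complex + coupling partner → loaded catalyst (846.0 M⁻¹ h⁻¹)
    loaded catalyst → product + free catalyst (4.572 h⁻¹)
    free catalyst + coupling partner → spent catalyst + coupling partner (2.182 M⁻¹ h⁻¹)
    coupling partner → lost reagent (0.09216 h⁻¹)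

Put the epsilon run's 19.9 h and its r into the law, and product reaches a quarter of that run's charge at 36.1 h. The epsilon run itself gets there at 36.6 h.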